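Late in the teal and amber runs, target falls at about 0.247 d⁻¹, the mean of what the two runs give from 4.00 d to 8.00 d. That loss has to be set against the supply of target.

| flask | substrate | reagent in the second phase | remark | time | volume of the second phase over the first |
|---|---|---|---|---|---|
| teal | 0.027 M (fed, over 30 h) | 0.0095 M | run made earlier |  |  |
| amber | 0.027 M (fed, over 30 h) | 0.014 M | run made earlier |  |  |
| flask | 0.027 M (fed, over 30 h) | 0.0189 M |  | 12 d | 0.50 |

- teal (time / d: target / %): 0.625: 4.8; 1.04: 8.6; 1.67: 15.5; 2.50: 16.5; 4.00: 14.6; 8.00: 4.8
- amber (time / d: target / %): 0.625: 5.4; 1.04: 12.8; 1.67: 21.0; 2.50: 24.4; 4.00: 20.4; 8.00: 8.6

(each reading ± 0.5 percentage points)

- time up to 12 d at which target stands highest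
- the amount of target, in percent of the substrate charged, at that time

- target is meant together with its product in the second phase
- in the second phase: reagent in the second phase, product in the second phase; everything else is in the first
- charges count per volume of the first phase; a concentration in a rate is the amount of a species over the volume of its own phase; every rate counts per litre of the first phase
- the numbers in the tables scatter with a standard deviation of 0.5 percentage points
- reactions considered so far: reagent in the reaction phase <-> reagent in the second phase; target <-> product in the second phase; substrate + reagent in the reaction phase -> target; target -> over-reaction product; target -> decomposed product; substrate <-> dormant form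
- the earlier runs hold the two phases in the same ratio of volumes as the flask asked about
- percentages count the whole charge, also what has not yet gone in

Build the flask up one process at a time. With the step from substrate and reagent in the reaction phase to target alone, one reagent gives one target. Reagent in the second phase is the limiting reagent, so by this step alone the flask could hold 70.0% of the substrate charged.

Now add the loss of target. As a first reckoning, treat substrate as steady once it is fed: reagent is then used up in a pseudo-first-order way, so supply and loss each run at a rate per day. Dividing one by the other removes time, and at a fixed substrate charge the peak, taken as a share of the reagent charge, should then follow that ratio and not the size of the reagent charge. Call the peak of target over the reagent charge, both as fractions of the substrate charged, the reagent return. The amber readings give 0.471 and the teal readings give 0.469. For the flask, this return puts target at 33.0%.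

Then add the rest. The volume ratio is the same in the teal run, the amber run and the flask, so you take the passage between phases as already inside the return. But the flask can spend a larger fraction of its substrate than amber can, and some substrate goes to the dormant form, so supply should slacken sooner. You therefore commit to a little under that figure, near 2.50 d.

The forecast says 31.5% at 2.6 d, from the same scaling, with substrate depletion and dormant-form storage “trimming the peak slightly and pushing it a little later”.

    reagent in the reaction phase ⇌ reagent in the second phase, rate k1*([reagent in the reaction phase] - [reagent in the second phase]/K1) per volume of the first phase (partition coefficient = 0.350, kL = 0.00150 min⁻¹)
    target ⇌ product in the second phase, rate k2*([target] - [product in the second phase]/K2) per volume of the first phase (partition coefficient = 0.250, kL = 0.00100 min⁻¹)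
    substrate + reagent in the reaction phase → target (k = 0.0270 M⁻¹ min⁻¹)
    target → over-reaction product (k = 7.30 × 10⁻⁵ min⁻¹)
    target → decomposed product (k = 1.90 × 10⁻⁴ min⁻¹)
    substrate ⇌ dormant form (K = 0.290, k = 6.80 × 10⁻⁵ min⁻¹)

The flask peaks at 30.4% at 2.46 d, a reagent return of 0.434, which is less than the amber readings gave. At 12.0 d in the flask, reagent in the reaction phase has a half-life of 2.7 d by the step to target, with 24.4% of the substrate left. At that time, reaction-phase target in the flask has a slightly shorter half-life by the step to decomposed product, 2.5 d. The neighbour flask with 0.11 M of substrate and the same reagent charge peaks at 12.3%, a reagent return of 0.714.

The data were computed with constants of no real substance; noise was put on by code.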